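## Structural features

The target is a flavone: a benzo ring (ring A, C4a to C8a) fused along C4a–C8a to a 4-pyranone (ring C: O1, C2, C3, C4). Ring C carries a methoxy group at C3 and, through one C–C bond at C2, a 3,4,5-trihydroxyphenyl group (ring B). There is no stereocentre and no stereogenic double bond, so the problem is purely one of constitution and of oxygen differentiation. Ring A bears oxygen on four of its six carbons: free hydroxyls at C5 and C8, a methyl ether at C7 and the ring oxygen O1 at C8a; only C6 carries hydrogen. The C5/C8 pair is a para-hydroquinone and ring B is a pyrogallol; both autoxidise readily, above all under base, so the free polyphenol should be released last under neutral, reducing conditions. The real difficulty is to tell the four ring A oxygens apart (two free, one methylated, one built into ring C) while keeping the C3 and C7 methyl ethers and freeing three ring B hydroxyls. The key step exploits the para relation of C5 and C8: at the quinone oxidation level C8a becomes an electrophilic carbon, β to the C5 and C4 carbonyls through C4a, and its methoxy group can be displaced by the enol oxygen on C2. That forms O1–C8a, closes ring C and leaves the C7 methoxy as the only methyl ether on ring A.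

## Logic of the disconnections

13 back to 11 (through 12). No skeletal bond is cut. The five O–H bonds of 13 are traced back to three O-benzyl bonds on ring B and to the two quinone carbonyls at C5 and C8. The hydroquinone and the pyrogallol are the fragile parts and should appear last; both changes are reductions, so one operation serves, passing through 12. The gain is that every earlier intermediate is non-phenolic and easy to handle. The demand is that the reduction stops short of the C2=C3 bond, leaves the methyl ethers at C3 and C7 alone, and that 13 is isolated without air.

11 back to 9 (through 10). The O1–C8a bond of ring C is cut and the ring A quinone is taken back to the fully methylated arene. At the quinone level C8a is an acceptor with a built-in leaving group, so the ring oxygen can be supplied by the enol of an open-chain 1,3-diketone. The same oxidation that creates the acceptor also picks C5 and C8 for unmasking, because they are the only para pair. The gain is that ring C and the differentiation of four methyl ethers are settled together, with no protecting group on ring A. The demand is that the oxidation takes ring A before the enolizable diketone or ring B, and that closure uses the C8a methoxy and not the C7 methoxy.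

9 back to 5 and 7. The bond between the methoxy-bearing carbon (future C3) and the ring B carbonyl carbon (future C2) is cut. It lies α to a ketone and is made by acylating an enolate. The gain is two halves of similar size, each one step from a commercial compound. The demand is C-acylation and not O-acylation of 8, in the presence of a product that is more acidic than 5.

7 back to 6. Only the C–Cl bond is changed; this is carboxyl activation and nothing else. The demand is merely that the benzyl ethers survive.

5 back to 1 and 2. The bond between ring A (future C4a) and the ketone carbon (future C4) is cut. 1 has a single kind of ring hydrogen, flanked by two methoxy groups, so metalation to 3 can only occur at the future C4a, and 2 stops at the ketone stage through 4. The gain is that symmetric, commercial 1 already holds all four ring A oxygens in the right places. The demand is that the hindered aryl anion adds to the amide carbonyl and does not act as a base.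

## Other disconnections considered

Alternative 1: The cut goes through O1–C8a and C4–C4a. Ring A arrives as the aryne released by CsF from 3,5-dimethoxy-2-(trimethylsilyl)phenyl triflate A1, and C2–C3–C4 with ring B arrives as (Z)-2-methoxy-3-[3,4,5-tris(benzyloxy)phenyl]prop-2-enoic acid A2. In the forward step the carboxylate oxygen would add to the aryne carbon remote from the flanking methoxy group, and the aryl anion would attack the carboxyl carbon, transferring the acyl group to carbon. The product is the 2'-hydroxy-α-methoxychalcone A3; no ring closes.
- In favour: two bonds form in one mild operation, benzyl ethers tolerate fluoride, and the regiochemistry follows from aryne distortion by the methoxy group. Insertion of arynes into the C–O bond of carboxylic acids is an established reaction type, so on precedent for the key step this alternative is better than the chosen plan.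
- Against: ring A comes with only the C5 and C7 oxygens. After oxidative cyclisation of A3 to the 3,5,7-trimethoxyflavone A4, the C8 oxygen would have to be added by selective 5-O-demethylation and an Elbs para-hydroxylation with K2S2O8, a step of generally modest efficiency on flavones. Protonation of the aryl anion by the free acid (giving an aryl ester) would compete with acyl transfer.
- Comparison: structurally, the chosen plan carries all four ring A oxygens from 1 and sets the C5/C8 oxidation level in the ring-forming step, whereas here one oxygen is added late. Mechanistically, the alternative's key step is on firmer ground but its late oxidation is weak. On convergence the two are equal. On step economy, A1 and A2 each need a few steps, so about ten or eleven steps would be expected against five.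

Alternative 2: The cut removes C4 as carbon monoxide, disconnecting both C4a–C4 and C4–C3. This leaves the ring A iodide 3-(benzyloxy)-1-iodo-4,6-dimethoxy-2-(methoxymethoxy)benzene A5 and 2-methoxy-1-[3,4,5-tris(benzyloxy)phenyl]ethan-1-one A6. In the forward step A5 would add oxidatively to zerovalent palladium (Pd(dba)2 with Xantphos), CO would insert, and the enolate of A6 would attack the aroyl complex of divalent palladium. Reductive elimination gives the 1,3-diketone A7; no ring closes.
- In favour: it is a three-component coupling of a known reaction type (carbonylative α-arylation of ketones). Each ring A oxygen carries its own label (methoxymethyl for the future O1, benzyl for O8, methyl for O5 and O7), so ring closure after acetal removal is an ordinary cyclodehydration. In predictability of which oxygen becomes O1 this alternative is better than the chosen plan, and it needs no oxidant near an enolizable diketone. It is equal in that the same kind of 2-methoxy-1,3-diketone is the pivotal intermediate.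
- Against: A5 is a very electron-rich iodide with two ortho substituents, so oxidative addition and acyl transfer would be slow, and direct arylation without CO or reduction could intrude. The enolate of A6 is a secondary α-alkoxy enolate, outside the usual scope. The C5 oxygen ends as a methyl ether that must later be cleaved selectively beside those at C3 and C7. A5 with four different oxygen substituents would need about five steps.
- Comparison: the alternative's mechanism is a well-understood catalytic cycle, against a tandem without direct precedent. On step economy it stands at roughly ten steps plus handling of CO, against five.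

Alternative 3: The cut is C4a–C5; ring A is built from a four-carbon squarate unit on a preformed ring C. The C6-lithiated form of 3-methoxy-2-[3,4,5-tris(benzyloxy)phenyl]-4H-pyran-4-one A8 would add to the more electrophilic carbonyl of 3-methoxycyclobut-3-ene-1,2-dione A9 to give the 4-hydroxycyclobutenone A10. Heating A10 should open it to a dienylketene whose ketene carbon bonds to the pyranone C5–H (future C4a) in a 6π-electrocyclisation. Tautomerisation then gives the hydroquinone A11, which has the same structure as 12.
- In favour: the 5,8-hydroquinone level and the C7 methoxy come directly from the squarate unit, with no oxidant and no choice among methyl ethers. The thermal ring expansion of 4-aryl- and 4-alkenyl-4-hydroxycyclobutenones is a well-known reaction type. On both points it is better than the chosen plan, and it is equal in the end game (one hydrogenolysis).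
- Against: it rests on C6 metalation of a 4-pyranone, a ring prone to nucleophilic opening and conjugate addition. Addition to A9 must take place at the carbonyl next to the methoxy-bearing carbon. The electrocyclisation onto a pyranone carbon must outrun closure of the hydroxyl onto the ketene, which would give a butenolide.
- Comparison: structurally, the alternative builds ring A last and the chosen plan builds ring C last. On step economy, A8 and A9 each need several steps, so about nine or ten steps would be expected against five.

Key step: step 4

Remarks on the chemistry (assumptions):
- Atoms are labelled by flavone numbering throughout, including in open-chain compounds ("future C4a").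
- 13 has no stereocentre. 9 is racemic at its methine carbon and that centre becomes sp2 in step 4; 4 is racemic and transient.
- 1, 2 and 6 are taken as commercial.
- The skeleton of the diketone precursor 9 is kept unchanged, and its structure and that of 11 were checked atom by atom against 13. Two design choices are made around it. Ring B carries plain benzyl ethers, which resist the cerium oxidant and fall in the same reduction that converts the quinone. The ring closure is run as a separate, anhydrous, acid-catalysed stage after a short cold oxidation.

## Route

Step 1
Reactants: 1 1,2,3,5-tetramethoxybenzene; 2 N,2-dimethoxy-N-methylacetamide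
Product: 5 2-methoxy-1-(2,3,4,6-tetramethoxyphenyl)ethan-1-one, via (2,3,4,6-tetramethoxyphenyl)lithium 3 (not isolated), via lithium hemiaminal adduct 4 (not isolated)
Conditions: n-BuLi (1.1 equiv), TMEDA (1.1 equiv), THF, 0 °C, 1 h; then 2 (1.2 equiv), −78 → 0 °C; 1 M HCl
Reagents that add atoms: none
Why: Directed ortho-metalation followed by a Weinreb ketone synthesis: 1 has one kind of ring hydrogen, flanked by two methoxy groups, so lithiation to 3 is regiochemically unambiguous, the chelated adduct 4 persists until the acid quench so no second addition occurs, and no Lewis acid is present that could cleave an ortho methyl ether.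

Step 2
Reactants: 6 3,4,5-tris(benzyloxy)benzoic acid
Product: 7 3,4,5-tris(benzyloxy)benzoyl chloride
Conditions: (COCl)2 (1.3 equiv), DMF (cat.), CH2Cl2, 0 → 23 °C; evaporation, used crude
Reagents that add atoms: oxalyl chloride, ClC(=O)C(=O)Cl
Why: Standard acid chloride formation through the chloroiminium species formed from DMF; the by-products are gases and aryl benzyl ethers are inert to these conditions.

Step 3
Reactants: 5 2-methoxy-1-(2,3,4,6-tetramethoxyphenyl)ethan-1-one; 7 3,4,5-tris(benzyloxy)benzoyl chloride
Product: 9 2-methoxy-1-(2,3,4,6-tetramethoxyphenyl)-3-[3,4,5-tris(benzyloxy)phenyl]propane-1,3-dione (racemic, enolizable), via lithium enolate 8 (not isolated)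
Conditions: LiN(SiMe3)2 (2.2 equiv), THF/toluene, −78 °C; then 7 (1.0 equiv), −78 → 0 °C; aq. NH4Cl
Reagents that add atoms: none
Why: Claisen-type C-acylation of a ketone lithium enolate with an aroyl chloride: lithium is held between the enolate oxygen and the α-methoxy group, and tight ion pairing in THF/toluene should favour attack through carbon; the second equivalent of base converts the product into its diketonate, which protects it from further acylation.

Step 4
Reactants: 9 2-methoxy-1-(2,3,4,6-tetramethoxyphenyl)-3-[3,4,5-tris(benzyloxy)phenyl]propane-1,3-dione
Product: 11 3,7-dimethoxy-2-[3,4,5-tris(benzyloxy)phenyl]-4H-chromene-4,5,8-trione, via acylquinone 10 (not isolated)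
Conditions: (NH4)2Ce(NO3)6 (2.2 equiv), MeCN/H2O 3:1, 0 °C, 15 min; extraction into CH2Cl2; then camphorsulfonic acid (10 mol %), dry CH2Cl2, 23 °C
Reagents that add atoms: water, O
Why: Proposed new method: tetravalent cerium removes an electron from the tetra-alkoxy ring A of 9, water adds at the methoxy-bearing C5 and C8 and two molecules of methanol leave, which is the established oxidative demethylation of 1,4-dimethoxyarenes and should give acylquinone 10. In 10 the carbon C8a carries a methoxy leaving group, is β to both the C5 quinone carbonyl and the C4 ketone through C4a and α to the C8 carbonyl, so it is a doubly activated vinylogous ester carbon; the acid-catalysed enol of the ring B carbonyl adds through oxygen in a 6-endo-trig conjugate addition and methanol is expelled, forming O1–C8a and ring C. The closest known reaction types are this cerium oxidation and the addition–elimination of oxygen, nitrogen and sulfur nucleophiles at 2-methoxy-1,4-benzoquinones; new is their use in sequence with an enol oxygen to close a chromone. No stereocentre is formed, and the racemic methine of 9 becomes the sp2 carbon C3. The selectivity needed is among four methyl ethers: only C5 and C8 are para to each other, only the C8a methoxy is doubly activated and within reach of a six-membered transition state, and the C7 methoxy, a simple vinylogous ester beyond reach of the enol, is kept by excluding water and external nucleophiles in the closing stage. Ring B should be spared because its aroyl-deactivated trialkoxy ring and plain benzyl ethers are harder to oxidise than ring A, whose ketone is twisted out of conjugation by two ortho methoxy groups, and the diketone is expected to sit mainly in the less oxidisable diketo form. If water displaces the C8a methoxy first, the resulting hydroxyquinone can still condense with the ring B ketone under the same acid to give 11, so that side path converges.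

Step 5
Reactants: 11 3,7-dimethoxy-2-[3,4,5-tris(benzyloxy)phenyl]-4H-chromene-4,5,8-trione
Product: 13 5,8-dihydroxy-3,7-dimethoxy-2-(3,4,5-trihydroxyphenyl)-4H-chromen-4-one, via hydroquinone tribenzyl ether 12 (not isolated)
Conditions: H2 (1 atm), Pd/C (10 wt %), THF/MeOH 1:1, 23 °C; filtration under argon, degassed solvents
Reagents that add atoms: none
Why: Heterogeneous hydrogenation and hydrogenolysis: the quinone is reduced first to 12, then the three aryl benzyl ethers are cleaved to toluene; the tetrasubstituted, vinylogous-ester C2=C3 bond of the chromone and the aryl methyl ethers should not react under one atmosphere of hydrogen at room temperature.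

## Compound list

1 | 1,2,3,5-tetramethoxybenzene | COc1cc(OC)c(OC)c(OC)c1 | starting material
2 | N,2-dimethoxy-N-methylacetamide | COCC(=O)N(C)OC | starting material
3 | (2,3,4,6-tetramethoxyphenyl)lithium | [Li]c1c(OC)cc(OC)c(OC)c1OC | intermediate (not isolated)
4 | lithium 2-methoxy-1-[methoxy(methyl)amino]-1-(2,3,4,6-tetramethoxyphenyl)ethan-1-olate (racemic) | COCC(O[Li])(N(C)OC)c1c(OC)cc(OC)c(OC)c1OC | intermediate (not isolated)
5 | 2-methoxy-1-(2,3,4,6-tetramethoxyphenyl)ethan-1-one | COCC(=O)c1c(OC)cc(OC)c(OC)c1OC | intermediate
6 | 3,4,5-tris(benzyloxy)benzoic acid | OC(=O)c1cc(OCc2ccccc2)c(OCc2ccccc2)c(OCc2ccccc2)c1 | starting material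
7 | 3,4,5-tris(benzyloxy)benzoyl chloride | ClC(=O)c1cc(OCc2ccccc2)c(OCc2ccccc2)c(OCc2ccccc2)c1 | intermediate
8 | lithium (Z)-2-methoxy-1-(2,3,4,6-tetramethoxyphenyl)ethen-1-olate (chelated Z geometry assumed; of no consequence) | [Li]O/C(=C\OC)c1c(OC)cc(OC)c(OC)c1OC | intermediate (not isolated)
9 | 2-methoxy-1-(2,3,4,6-tetramethoxyphenyl)-3-[3,4,5-tris(benzyloxy)phenyl]propane-1,3-dione (racemic, enolizable) | COc1cc(OC)c(C(=O)C(OC)C(=O)c2cc(OCc3ccccc3)c(OCc3ccccc3)c(OCc3ccccc3)c2)c(OC)c1OC | intermediate
10 | 1-(2,4-dimethoxy-3,6-dioxocyclohexa-1,4-dien-1-yl)-2-methoxy-3-[3,4,5-tris(benzyloxy)phenyl]propane-1,3-dione (racemic) | COC1=CC(=O)C(C(=O)C(OC)C(=O)c2cc(OCc3ccccc3)c(OCc3ccccc3)c(OCc3ccccc3)c2)=C(OC)C1=O | intermediate (not isolated)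
11 | 3,7-dimethoxy-2-[3,4,5-tris(benzyloxy)phenyl]-4H-chromene-4,5,8-trione | COC1=CC(=O)c2c(=O)c(OC)c(-c3cc(OCc4ccccc4)c(OCc4ccccc4)c(OCc4ccccc4)c3)oc2C1=O | intermediate
12 | 5,8-dihydroxy-3,7-dimethoxy-2-[3,4,5-tris(benzyloxy)phenyl]-4H-chromen-4-one | COc1cc(O)c2c(=O)c(OC)c(-c3cc(OCc4ccccc4)c(OCc4ccccc4)c(OCc4ccccc4)c3)oc2c1O | intermediate (not isolated)
13 | 5,8-dihydroxy-3,7-dimethoxy-2-(3,4,5-trihydroxyphenyl)-4H-chromen-4-one (5,8,3',4',5'-pentahydroxy-3,7-dimethoxyflavone) | COc1cc(O)c2c(=O)c(OC)c(-c3cc(O)c(O)c(O)c3)oc2c1O | target

## Step count and risks

Total step count: 5. Longest linear sequence: 4 steps (steps 1, 3, 4 and 5, from 1 to 13); step 2 is a one-step branch.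

Least certain steps:

Step 4 (key step, proposed new method). The most likely failure is one-electron oxidation of the enol form of the diketone chain by tetravalent cerium in competition with oxidation of ring A, leading to radical coupling or nitrate trapping at the methine carbon. Second, the ring closure may stall, or be overtaken by hydrolysis of the C7 vinylogous ester while water is still present. The fallback uses known chemistry and closes ring C before the oxidation. It sets out from 5. Chelation-directed mono-demethylation with BCl3 (CH2Cl2, −78 → 0 °C), expected at the methoxy group flanked by the carbonyl and a second methoxy group, should give 1-(2-hydroxy-3,4,6-trimethoxyphenyl)-2-methoxyethan-1-one F1; this regiochemistry would need to be confirmed before going on. Its lithium dianion (LiN(SiMe3)2, 3 equiv, THF, −78 °C) would be C-acylated with 7 to 1-(2-hydroxy-3,4,6-trimethoxyphenyl)-2-methoxy-3-[3,4,5-tris(benzyloxy)phenyl]propane-1,3-dione F2. Acid-catalysed cyclodehydration (TsOH cat., toluene, 80 °C) would then give 3,5,7,8-tetramethoxy-2-[3,4,5-tris(benzyloxy)phenyl]-4H-chromen-4-one F3. Oxidative demethylation of the C5/C8 para pair of F3 with (NH4)2Ce(NO3)6 in aqueous MeCN, the ordinary use of this reagent on a 1,4-dimethoxyarene that no longer holds an enolizable diketone, comes back to the route at 11. The cost is three extra steps.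

Step 3. The likely failure is O-acylation of 8 (enol ester formation) in competition with C-acylation, together with consumption of 7 by the amide base. The fallback sets out from 5. Aldol addition of its enolate (LiN(iPr)2, THF, −78 °C) to commercial 3,4,5-tris(benzyloxy)benzaldehyde would give 3-hydroxy-2-methoxy-1-(2,3,4,6-tetramethoxyphenyl)-3-[3,4,5-tris(benzyloxy)phenyl]propan-1-one F4 as a mixture of diastereomers, both centres being lost later. Oxidation with Dess–Martin periodinane (CH2Cl2, 23 °C) then comes back to the route at 9. An aldehyde offers the enolate no O-acylation path, so the C–C bond is secured at the price of one step.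

Step 1. The likely failure is proton transfer from the α-CH2 group of 2 to the hindered aryllithium 3, which returns 1, or base-induced loss of formaldehyde from the N-methoxy group, in place of carbonyl addition. The fallback sets out from 1: Friedel–Crafts acylation with methoxyacetyl chloride (SnCl4, CH2Cl2, −20 °C) comes back directly at 5. The mild Lewis acid and low temperature are chosen to hold back cleavage of an ortho methyl ether and decarbonylation of the acylium ion. No compound outside the list is made.

Step 5. The likely failures are slow saturation of the C2=C3 bond on prolonged contact with the catalyst, and autoxidation of the hydroquinone and pyrogallol units while the catalyst is filtered off. The fallback sets out from 11: reduction with Na2S2O4 (EtOAc/H2O, 23 °C) to 12, then debenzylation with BCl3 and pentamethylbenzene (CH2Cl2, −78 °C; MeOH quench), which arrives at 13 with an acidic, metal-free work-up. Aryl methyl ethers should not be cleaved at this temperature. No compound outside the list is made.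

## Further compounds

F1 | step 4 | 1-(2-hydroxy-3,4,6-trimethoxyphenyl)-2-methoxyethan-1-one | COCC(=O)c1c(O)c(OC)c(OC)cc1OC
F2 | step 4 | 1-(2-hydroxy-3,4,6-trimethoxyphenyl)-2-methoxy-3-[3,4,5-tris(benzyloxy)phenyl]propane-1,3-dione (racemic, enolizable) | COc1cc(OC)c(C(=O)C(OC)C(=O)c2cc(OCc3ccccc3)c(OCc3ccccc3)c(OCc3ccccc3)c2)c(O)c1OC
F3 | step 4 | 3,5,7,8-tetramethoxy-2-[3,4,5-tris(benzyloxy)phenyl]-4H-chromen-4-one | COc1cc(OC)c2c(=O)c(OC)c(-c3cc(OCc4ccccc4)c(OCc4ccccc4)c(OCc4ccccc4)c3)oc2c1OC
F4 | step 3 | 3-hydroxy-2-methoxy-1-(2,3,4,6-tetramethoxyphenyl)-3-[3,4,5-tris(benzyloxy)phenyl]propan-1-one (mixture of diastereomers, racemic) | COc1cc(OC)c(C(=O)C(OC)C(O)c2cc(OCc3ccccc3)c(OCc3ccccc3)c(OCc3ccccc3)c2)c(OC)c1OC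
F0 | step 1 | none | none
F0 | step 5 | none | none
A1 | alternative 1 | 3,5-dimethoxy-2-(trimethylsilyl)phenyl trifluoromethanesulfonate | COc1cc(OC)c([Si](C)(C)C)c(OS(=O)(=O)C(F)(F)F)c1
A2 | alternative 1 | (Z)-2-methoxy-3-[3,4,5-tris(benzyloxy)phenyl]prop-2-enoic acid | CO/C(=C\c1cc(OCc2ccccc2)c(OCc2ccccc2)c(OCc2ccccc2)c1)C(=O)O
A3 | alternative 1 | (Z)-1-(2-hydroxy-4,6-dimethoxyphenyl)-2-methoxy-3-[3,4,5-tris(benzyloxy)phenyl]prop-2-en-1-one | COc1cc(O)c(C(=O)/C(OC)=C/c2cc(OCc3ccccc3)c(OCc3ccccc3)c(OCc3ccccc3)c2)c(OC)c1
A4 | alternative 1 | 3,5,7-trimethoxy-2-[3,4,5-tris(benzyloxy)phenyl]-4H-chromen-4-one | COc1cc(OC)c2c(=O)c(OC)c(-c3cc(OCc4ccccc4)c(OCc4ccccc4)c(OCc4ccccc4)c3)oc2c1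
A5 | alternative 2 | 3-(benzyloxy)-1-iodo-4,6-dimethoxy-2-(methoxymethoxy)benzene | COCOc1c(I)c(OC)cc(OC)c1OCc1ccccc1
A6 | alternative 2 | 2-methoxy-1-[3,4,5-tris(benzyloxy)phenyl]ethan-1-one | COCC(=O)c1cc(OCc2ccccc2)c(OCc2ccccc2)c(OCc2ccccc2)c1
A7 | alternative 2 | 1-[3-(benzyloxy)-4,6-dimethoxy-2-(methoxymethoxy)phenyl]-2-methoxy-3-[3,4,5-tris(benzyloxy)phenyl]propane-1,3-dione (racemic, enolizable) | COCOc1c(C(=O)C(OC)C(=O)c2cc(OCc3ccccc3)c(OCc3ccccc3)c(OCc3ccccc3)c2)c(OC)cc(OC)c1OCc1ccccc1
A8 | alternative 3 | 3-methoxy-2-[3,4,5-tris(benzyloxy)phenyl]-4H-pyran-4-one | COc1c(-c2cc(OCc3ccccc3)c(OCc3ccccc3)c(OCc3ccccc3)c2)occc1=O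
A9 | alternative 3 | 3-methoxycyclobut-3-ene-1,2-dione | COC1=CC(=O)C1=O
A10 | alternative 3 | 4-hydroxy-3-methoxy-4-{5-methoxy-4-oxo-6-[3,4,5-tris(benzyloxy)phenyl]-4H-pyran-2-yl}cyclobut-2-en-1-one (racemic) | COC1=CC(=O)C1(O)c1cc(=O)c(OC)c(-c2cc(OCc3ccccc3)c(OCc3ccccc3)c(OCc3ccccc3)c2)o1
A11 | alternative 3 | 5,8-dihydroxy-3,7-dimethoxy-2-[3,4,5-tris(benzyloxy)phenyl]-4H-chromen-4-one | COc1cc(O)c2c(=O)c(OC)c(-c3cc(OCc4ccccc4)c(OCc4ccccc4)c(OCc4ccccc4)c3)oc2c1O
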